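## Retrosynthetic overview

1. Carbocycle numbering: C1 = CH bearing the side chain, C2 = CMe2, C3 = CHOH, C4 and C5 = CH2, C6 = C(=CH2). The last bond made is the allylic CH2–O bond, by Mitsunobu coupling of 4-hydroxy-5-methylcoumarin with the primary hydroxyl of the monocyclic diol.
2. C6=CH2 comes from C6=O by Wittig methylenation. Excising C1 from this cyclohexanone leaves (S)-3-silyloxy-2,2-dimethylcyclopentanone plus one carbenoid carbon. That carbon carries the whole side chain (C6 of geraniol, used as a 1-chloroalkyl p-tolyl sulfoxide).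
3. Enabling feature: C1 lies between the quaternary C2 and the latent carbonyl C6. Without C1, the ring C2–C3–C4–C5–C6 is a cyclopentanone whose C=O is flanked by a quaternary carbon (the better migrating group) and a CH2. After insertion, C1–H is α to C6=O, so C1 can be equilibrated against C3 to the cis-1,3-diequatorial arrangement.
4. C3 comes from CBS desymmetrisation of the C2v-symmetric 2,2-dimethylcyclopentane-1,3-dione. The (E)-alkene comes from geraniol.
5. Ring order: cyclopentane (bought) is enlarged to the cyclohexane in step 8; the pyranone ring is closed on a bought benzene ring in step 11; the two halves are joined last.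

Key step: step 8

Remark: 2,2-dimethylcyclopentane-1,3-dione, geraniol and 1-(2-hydroxy-6-methylphenyl)ethan-1-one are taken as commercial. The sulfur, C–Cl and carbinol stereocentres in 9–13 are carried as mixtures, because step 8 erases them.

## Route

Step 1
Reactants: 1 2,2-dimethylcyclopentane-1,3-dione
Product: 2 (3S)-3-hydroxy-2,2-dimethylcyclopentan-1-one
Conditions: (R)-Me-CBS (10 mol %), BH3·SMe2 (0.6 equiv, slow addition), THF, −30 °C; MeOH, then aq. work-up
Reagents that add atoms: none
Why: Corey–Bakshi–Shibata reduction desymmetrises the dione, because the catalyst distinguishes the quaternary (large) from the CH2 (small) flank of the homotopic carbonyls, so the (R)-catalyst should give the (S)-carbinol that becomes C3.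

Step 2
Reactants: 2 (3S)-3-hydroxy-2,2-dimethylcyclopentan-1-one
Product: 3 (3S)-3-[(tert-butyldimethylsilyl)oxy]-2,2-dimethylcyclopentan-1-one
Conditions: TBSCl, imidazole, DMAP (cat.), DMF, 40 °C
Reagents that add atoms: tert-butyldimethylsilyl chloride, C[Si](C)(Cl)C(C)(C)C
Why: Standard silyl ether formation under weakly basic conditions avoids retro-aldol opening of the β-hydroxy ketone and does not touch the stereocentre.

Step 3
Reactants: 4 geraniol
Product: 5 geranyl TBS ether, tert-butyl{[(2E)-3,7-dimethylocta-2,6-dien-1-yl]oxy}dimethylsilane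
Conditions: TBSCl, imidazole, CH2Cl2, 0 °C → rt
Reagents that add atoms: tert-butyldimethylsilyl chloride, C[Si](C)(Cl)C(C)(C)C
Why: Standard silylation of a primary allylic alcohol keeps the (E)-alkene geometry.

Step 4
Reactants: 5 geranyl TBS ether
Product: 7 (4E)-6-[(tert-butyldimethylsilyl)oxy]-4-methylhex-4-en-1-ol, via secondary ozonide 6 (not isolated)
Conditions: O3 (1.0 equiv), CH2Cl2, −78 °C; then NaBH4, MeOH, −78 °C → rt
Reagents that add atoms: ozone, [O-][O+]=O
Why: In this chemoselective ozonolysis with reductive work-up, the isopropylidene alkene is more electron-rich than the 2,3-alkene (deactivated inductively by the allylic silyloxy group), so one equivalent of ozone should cleave only the terminal alkene.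

Step 5
Reactants: 7 (4E)-6-[(tert-butyldimethylsilyl)oxy]-4-methylhex-4-en-1-ol
Product: 8 tert-butyldimethyl{[(2E)-3-methyl-6-(p-tolylsulfanyl)hex-2-en-1-yl]oxy}silane
Conditions: (p-TolS)2, Bu3P, THF, rt
Reagents that add atoms: di-p-tolyl disulfide, Cc1ccc(SSc2ccc(C)cc2)cc1
Why: In this Hata-type (Mitsunobu-like) thioetherification, the thiophosphonium salt activates the primary alcohol for SN2 displacement by p-toluenethiolate, and the silyl ether and alkene are inert.

Step 6
Reactants: 8 tert-butyldimethyl{[(2E)-3-methyl-6-(p-tolylsulfanyl)hex-2-en-1-yl]oxy}silane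
Product: 9 tert-butyldimethyl{[(2E)-3-methyl-6-(p-tolylsulfinyl)hex-2-en-1-yl]oxy}silane (racemic at sulfur)
Conditions: mCPBA (1.0 equiv), CH2Cl2, −78 °C
Reagents that add atoms: 3-chloroperoxybenzoic acid, OOC(=O)c1cccc(Cl)c1
Why: This is a chemoselective sulfide-to-sulfoxide oxidation in which sulfur reacts far faster than the trisubstituted alkene at −78 °C, and the sulfur stereocentre forms as a racemate that is irrelevant later.

Step 7
Reactants: 9 tert-butyldimethyl{[(2E)-3-methyl-6-(p-tolylsulfinyl)hex-2-en-1-yl]oxy}silane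
Product: 10 tert-butyl{[(2E)-6-chloro-3-methyl-6-(p-tolylsulfinyl)hex-2-en-1-yl]oxy}dimethylsilane (mixture of diastereomers)
Conditions: NCS, K2CO3, CH2Cl2, 0 °C → rt
Reagents that add atoms: N-chlorosuccinimide, O=C1CCC(=O)N1Cl
Why: α-Chlorination of a sulfoxide with NCS (Pummerer-like chlorooxosulfonium pathway) occurs at the only α-CH2 while K2CO3 scavenges acid, and the new C–Cl centre forms as a mixture that step 8 erases.

Step 8
Reactants: 3 (3S)-3-[(tert-butyldimethylsilyl)oxy]-2,2-dimethylcyclopentan-1-one; 10 tert-butyl{[(2E)-6-chloro-3-methyl-6-(p-tolylsulfinyl)hex-2-en-1-yl]oxy}dimethylsilane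
Product: 16 (2S,4S)-4-[(tert-butyldimethylsilyl)oxy]-2-{(3E)-5-[(tert-butyldimethylsilyl)oxy]-3-methylpent-3-en-1-yl}-3,3-dimethylcyclohexan-1-one, via lithiated chloro sulfoxide 11 (not isolated), via adduct lithium alkoxide 12 (not isolated), via magnesium β-oxido carbenoid 13 (not isolated), via ring-enlarged lithium enolate 14 (not isolated), via crude ketone of open C2 configuration 15 (not isolated)
Conditions: 10, LDA, THF, −78 °C; add 3; then i-PrMgCl (3 equiv), −78 → 0 °C; aq. NH4Cl; crude product, DBU (cat.), CH2Cl2, rt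
Reagents that add atoms: none
Why: Carbanion 11 adds to the carbonyl of 3, sulfoxide–magnesium exchange on alkoxide 12 unmasks the β-oxido carbenoid 13, and loss of chloride goes with a 1,2-shift of a ring C–C bond from the carbinol carbon to the exocyclic carbenoid carbon, which enters the ring and gives enolate 14; the closest known reaction type is the β-oxido carbenoid one-carbon ring enlargement of cycloalkanones with 1-chloroalkyl aryl sulfoxides, known for cyclopentanone to 2-alkylcyclohexanone. No ring is closed by cyclisation: the five-membered ring grows to the six-membered one by the 1,2-shift, and the same operation forms both ring bonds of C1 and attaches the complete side chain. The selectivity needed is migration of the quaternary CMe2 carbon rather than the CH2 carbon, and it rests on the higher migratory aptitude of the more substituted, more electron-rich α-carbon towards the electron-deficient carbenoid centre, as in enlargements of 2-alkylcycloalkanones. All stereoisomers of 10 and 12 (sulfur, C–Cl and carbinol centres) collapse into the single planar enolate 14, so the addition needs no stereocontrol. The new stereocentre (ketone C2, target C1) is governed by the silyloxy-bearing carbon: in the chair with equatorial OTBS, protonation should occur axially, anti to the axial methyl group, and DBU equilibration through the enol should funnel any trans epimer in 15 into the cis-2,4-diequatorial ketone 16. The silyloxy centre is safe because the α-carbon between it and the original carbonyl is quaternary and it is γ to the new carbonyl, so neither elimination nor epimerisation is open.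

Step 9
Reactants: 16 (2S,4S)-4-[(tert-butyldimethylsilyl)oxy]-2-{(3E)-5-[(tert-butyldimethylsilyl)oxy]-3-methylpent-3-en-1-yl}-3,3-dimethylcyclohexan-1-one
Product: 17 bis-TBS ether of (1S,3R)-3-[(3E)-5-hydroxy-3-methylpent-3-en-1-yl]-2,2-dimethyl-4-methylidenecyclohexan-1-ol
Conditions: Ph3PCH3Br (3 equiv), KOt-Bu (2.8 equiv), toluene, rt → 80 °C
Reagents that add atoms: methyltriphenylphosphonium bromide, C[P+](c1ccccc1)(c1ccccc1)c1ccccc1.[Br-]
Why: Wittig methylenation is established for 2-alkyl-3,3-dimethylcyclohexanones, and because the α-centre is already the thermodynamically preferred epimer, reversible enolisation by the ylide cannot erode it.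

Step 10
Reactants: 17 bis-TBS ether of (1S,3R)-3-[(3E)-5-hydroxy-3-methylpent-3-en-1-yl]-2,2-dimethyl-4-methylidenecyclohexan-1-ol
Product: 18 (1S,3R)-3-[(3E)-5-hydroxy-3-methylpent-3-en-1-yl]-2,2-dimethyl-4-methylidenecyclohexan-1-ol
Conditions: TBAF (4 equiv), THF, 50 °C; aq. work-up
Reagents that add atoms: none
Why: Fluoride cleaves both silyl ethers; warming serves the hindered secondary ether, and 17 has no base-sensitive group or acidic stereocentre.

Step 11
Reactants: 19 1-(2-hydroxy-6-methylphenyl)ethan-1-one
Product: 21 4-hydroxy-5-methyl-2H-chromen-2-one, via β-keto ester 20 (not isolated)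
Conditions: NaH (3 equiv), (EtO)2CO, toluene, reflux; aq. HCl
Reagents that add atoms: diethyl carbonate, CCOC(=O)OCC
Why: Claisen-type C-ethoxycarbonylation of the ketone enolate, then lactonisation of the phenoxide onto the ester (6-exo-trig acyl substitution), is the standard 4-hydroxycoumarin synthesis.

Step 12
Reactants: 18 (1S,3R)-3-[(3E)-5-hydroxy-3-methylpent-3-en-1-yl]-2,2-dimethyl-4-methylidenecyclohexan-1-ol; 21 4-hydroxy-5-methyl-2H-chromen-2-one
Product: 22 4-({(2E)-5-[(1R,3S)-3-hydroxy-2,2-dimethyl-6-methylidenecyclohexyl]-3-methylpent-2-en-1-yl}oxy)-5-methyl-2H-chromen-2-one (target)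
Conditions: PPh3, DIAD (1.1 equiv each), THF, 0 °C → rt
Reagents that add atoms: none
Why: In this Mitsunobu etherification the acidic 4-hydroxycoumarin should be O-alkylated by SN2 on the oxyphosphonium ion of the unhindered primary allylic alcohol, while the secondary hydroxyl next to the quaternary carbon is too hindered to be activated, and no stereocentre or alkene geometry is touched.

## Compound list

1 | 2,2-dimethylcyclopentane-1,3-dione | CC1(C)C(=O)CCC1=O | starting material
2 | (3S)-3-hydroxy-2,2-dimethylcyclopentan-1-one | CC1(C)[C@@H](O)CCC1=O | intermediate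
3 | (3S)-3-[(tert-butyldimethylsilyl)oxy]-2,2-dimethylcyclopentan-1-one | CC1(C)[C@@H](O[Si](C)(C)C(C)(C)C)CCC1=O | intermediate
4 | geraniol | CC(C)=CCC/C(C)=C/CO | starting material
5 | geranyl TBS ether | CC(C)=CCC/C(C)=C/CO[Si](C)(C)C(C)(C)C | intermediate
6 | secondary ozonide (3,3-dimethyl-5-substituted 1,2,4-trioxolane) | CC1(C)OOC(CC/C(C)=C/CO[Si](C)(C)C(C)(C)C)O1 | intermediate
7 | (4E)-6-[(tert-butyldimethylsilyl)oxy]-4-methylhex-4-en-1-ol | OCCC/C(C)=C/CO[Si](C)(C)C(C)(C)C | intermediate
8 | tert-butyldimethyl{[(2E)-3-methyl-6-(p-tolylsulfanyl)hex-2-en-1-yl]oxy}silane | Cc1ccc(SCCC/C(C)=C/CO[Si](C)(C)C(C)(C)C)cc1 | intermediate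
9 | tert-butyldimethyl{[(2E)-3-methyl-6-(p-tolylsulfinyl)hex-2-en-1-yl]oxy}silane (racemic at S) | Cc1ccc(S(=O)CCC/C(C)=C/CO[Si](C)(C)C(C)(C)C)cc1 | intermediate
10 | tert-butyl{[(2E)-6-chloro-3-methyl-6-(p-tolylsulfinyl)hex-2-en-1-yl]oxy}dimethylsilane (diastereomer mixture) | Cc1ccc(S(=O)C(Cl)CC/C(C)=C/CO[Si](C)(C)C(C)(C)C)cc1 | intermediate
11 | lithiated chloro sulfoxide | [Li]C(Cl)(CC/C(C)=C/CO[Si](C)(C)C(C)(C)C)S(=O)c1ccc(C)cc1 | intermediate
12 | adduct lithium alkoxide (tertiary cyclopentanolate, stereoisomer mixture apart from the (S)-silyloxy centre) | [Li]OC1(CC[C@H](O[Si](C)(C)C(C)(C)C)C1(C)C)C(Cl)(CC/C(C)=C/CO[Si](C)(C)C(C)(C)C)S(=O)c1ccc(C)cc1 | intermediate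
13 | magnesium β-oxido carbenoid | [Li]OC1(CC[C@H](O[Si](C)(C)C(C)(C)C)C1(C)C)C(Cl)([Mg]Cl)CC/C(C)=C/CO[Si](C)(C)C(C)(C)C | intermediate
14 | ring-enlarged lithium enolate | [Li]OC1=C(CC/C(C)=C/CO[Si](C)(C)C(C)(C)C)C(C)(C)[C@@H](O[Si](C)(C)C(C)(C)C)CC1 | intermediate
15 | crude ketone of open C2 configuration | O=C1CC[C@H](O[Si](C)(C)C(C)(C)C)C(C)(C)C1CC/C(C)=C/CO[Si](C)(C)C(C)(C)C | intermediate
16 | (2S,4S)-4-[(tert-butyldimethylsilyl)oxy]-2-{(3E)-5-[(tert-butyldimethylsilyl)oxy]-3-methylpent-3-en-1-yl}-3,3-dimethylcyclohexan-1-one | O=C1CC[C@H](O[Si](C)(C)C(C)(C)C)C(C)(C)[C@@H]1CC/C(C)=C/CO[Si](C)(C)C(C)(C)C | intermediate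
17 | bis-TBS ether of (1S,3R)-3-[(3E)-5-hydroxy-3-methylpent-3-en-1-yl]-2,2-dimethyl-4-methylidenecyclohexan-1-ol | C=C1CC[C@H](O[Si](C)(C)C(C)(C)C)C(C)(C)[C@@H]1CC/C(C)=C/CO[Si](C)(C)C(C)(C)C | intermediate
18 | (1S,3R)-3-[(3E)-5-hydroxy-3-methylpent-3-en-1-yl]-2,2-dimethyl-4-methylidenecyclohexan-1-ol | C=C1CC[C@H](O)C(C)(C)[C@@H]1CC/C(C)=C/CO | intermediate
19 | 1-(2-hydroxy-6-methylphenyl)ethan-1-one | CC(=O)c1c(C)cccc1O | starting material
20 | ethyl 3-(2-hydroxy-6-methylphenyl)-3-oxopropanoate | CCOC(=O)CC(=O)c1c(C)cccc1O | intermediate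
21 | 4-hydroxy-5-methyl-2H-chromen-2-one | Cc1cccc2oc(=O)cc(O)c12 | intermediate
22 | 4-({(2E)-5-[(1R,3S)-3-hydroxy-2,2-dimethyl-6-methylidenecyclohexyl]-3-methylpent-2-en-1-yl}oxy)-5-methyl-2H-chromen-2-one | C=C1CC[C@H](O)C(C)(C)[C@@H]1CC/C(C)=C/COc1cc(=O)oc2cccc(C)c12 | target

## Step count and risks

Total step count: 12.
Longest linear sequence: 9 steps (geraniol 4 to 22: steps 3, 4, 5, 6, 7, 8, 9, 10, 12).

**1. Step 8.**
- Three things may go wrong. The crowded tertiary sulfinyl carbanion may add only reversibly or incompletely to the carbonyl next to the quaternary carbon, through retro-addition or enolisation. The CH2 carbon may migrate in competition with the quaternary carbon. The carbenoid may be lost through a 1,2-hydride shift from the side chain.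
- The fallback sets out from 3 and 7 and returns at 16. It inserts the same carbon as a slim, neutral diazoalkane and enforces the direction of the shift with a temporary chlorine.
- Ketone 3 would be chlorinated at its only enolisable position (LDA, then TsCl as chlorine donor). This gives (3S)-3-[(tert-butyldimethylsilyl)oxy]-5-chloro-2,2-dimethylcyclopentan-1-one F1.
- Alcohol 7 would be oxidised with Dess–Martin periodinane to (4E)-6-[(tert-butyldimethylsilyl)oxy]-4-methylhex-4-enal F2. Condensation with tosylhydrazine gives the tosylhydrazone F3. Bamford–Stevens fragmentation of its sodium salt gives the diazoalkane F4.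
- Lewis-acid-promoted Büchner–Curtius–Schlotterbeck homologation of F1 with F4 (BF3·OEt2, CH2Cl2, −78 °C) should give the ring-enlarged chloro ketone F5. A halogen-bearing α-carbon does not migrate to the diazonium carbon, and the halogen raises the electrophilicity of the carbonyl.
- Zinc in acetic acid/THF removes the chlorine through the zinc enolate, and DBU equilibration leads to 16.

**2. Step 9.**
- The basic ylide may enolise the hindered ketone instead of adding to it, so conversion may stall.
- The fallback sets out from 16 and returns at 17, and replaces the Wittig reaction by a Peterson olefination run as addition followed by elimination.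
- The weakly basic organocerium reagent from Me3SiCH2Li and CeCl3 (THF, −78 °C) adds to 16 to give the β-hydroxysilane F6. KH in THF then triggers syn-elimination to 17.

**3. Step 12.**
- The ambident coumarinate may be alkylated at C3 or at the lactone carbonyl oxygen. The allylic oxyphosphonium ion may also be attacked in the SN2′ sense. The peri methyl group slows the wanted O-alkylation.
- The fallback sets out from 18 and 21 and returns at 22, with the polarity reversed.
- Coumarin 21 would be converted with POCl3 into 4-chloro-5-methyl-2H-chromen-2-one F7. The primary alkoxide of 18 (NaH, 1 equiv, THF, 0 °C) displaces chloride by addition–elimination at C4.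
- The ether oxygen then comes from the alcohol, so C-alkylation, carbonyl-O alkylation and allylic transposition are excluded. The hindered secondary alkoxide should not compete.

Further compounds
F1 | step 8 | (3S)-3-[(tert-butyldimethylsilyl)oxy]-5-chloro-2,2-dimethylcyclopentan-1-one | CC1(C)[C@@H](O[Si](C)(C)C(C)(C)C)CC(Cl)C1=O
F2 | step 8 | (4E)-6-[(tert-butyldimethylsilyl)oxy]-4-methylhex-4-enal | O=CCC/C(C)=C/CO[Si](C)(C)C(C)(C)C
F3 | step 8 | N-tosylhydrazone of F2 | Cc1ccc(S(=O)(=O)NN=CCC/C(C)=C/CO[Si](C)(C)C(C)(C)C)cc1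
F4 | step 8 | tert-butyl{[(2E)-6-diazo-3-methylhex-2-en-1-yl]oxy}dimethylsilane | [N-]=[N+]=CCC/C(C)=C/CO[Si](C)(C)C(C)(C)C
F5 | step 8 | (4S)-4-[(tert-butyldimethylsilyl)oxy]-6-chloro-2-{(3E)-5-[(tert-butyldimethylsilyl)oxy]-3-methylpent-3-en-1-yl}-3,3-dimethylcyclohexan-1-one | O=C1C(Cl)C[C@H](O[Si](C)(C)C(C)(C)C)C(C)(C)C1CC/C(C)=C/CO[Si](C)(C)C(C)(C)C
F6 | step 9 | (2S,4S)-4-[(tert-butyldimethylsilyl)oxy]-2-{(3E)-5-[(tert-butyldimethylsilyl)oxy]-3-methylpent-3-en-1-yl}-3,3-dimethyl-1-[(trimethylsilyl)methyl]cyclohexan-1-ol | C[Si](C)(C)CC1(O)CC[C@H](O[Si](C)(C)C(C)(C)C)C(C)(C)[C@@H]1CC/C(C)=C/CO[Si](C)(C)C(C)(C)C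
F7 | step 12 | 4-chloro-5-methyl-2H-chromen-2-one | Cc1cccc2oc(=O)cc(Cl)c12
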